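**Plan**
Numbering: the hydrindenone is numbered as an inden-4-one (C1–C3 cyclopentane CH2 groups, C3a and C7a the methyl-bearing fusion carbons, C4=O, C5=C6, C7 the ring CH2).
Enabling feature: the ring C3a–C4–C5–C6–C7–C7a carries its oxygen (C4) and its two methyls (C3a, C7a) in the pattern of a 2,3-dimethylphenol. The C4=O/C5=C6 enone reaches C7a through C7, so C7a is the δ-terminus of the cyclohexa-2,4-dienone that forms when that phenol is C-alkylated at C3a.
Retrosynthesis: saturate C1=C2 and hydrate a methallyl group last; cut C1–C7a (vinyl-radical closure onto the dienone, the last ring); cut C3a–C3 (dearomatising ortho-alkylation of a pentasubstituted phenol with 1,3-dibromopropene); then the chroman O–aryl bond, the aryl–methallyl bond and the aryl–CH2 bond.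
Forward: both six-membered carbocycles are bought as arenes and joined through (R)-2-methylglycidol by two copper-catalysed Grignard epoxide openings; a Claisen rearrangement and a palladium etherification (pyran ring) follow; then dearomatisation, and the cyclopentane is closed last.
Stereochemistry: chroman C2 comes from (R)-2-methylglycidol (no bond to that carbon is ever broken); C3a from reagent control in the dearomatising alkylation; C7a from the three-atom tether, which allows only the cis ring fusion.
Key step: step 11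

Remark: (R)-2-methylglycidol (9) is taken as a purchasable enantiopure building block, and 1,3-dibromopropene (18) is used as the commercial E/Z mixture because the bromoalkene geometry is erased in the vinyl radical.

**Route**

Step 1
Reactants: 1 2,3-dimethylanisole (1-methoxy-2,3-dimethylbenzene)
Product: 3 5-bromo-1-methoxy-2,3-dimethylbenzene, via aryl pinacol boronate 2 (not isolated)
Conditions: B2pin2, [Ir(cod)OMe]2 (1 mol %), dtbpy (2 mol %), THF, 80 °C; then CuBr2 (3 equiv), MeOH/H2O, 80 °C
Reagents that add atoms: copper dibromide CuBr2, Br[Cu]Br; bis(pinacolato)diboron, CC1(C)OB(OC1(C)C)B1OC(C)(C)C(C)(C)O1 (its boron is retained only in 2)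
Why: Iridium-catalysed C–H borylation (Hartwig–Miyaura type) is sterically governed and should select C5, the only ring C–H of 1 without an ortho substituent, and copper-mediated bromodeboronation then exchanges boron for bromine at the same carbon.

Step 2
Reactants: 3 5-bromo-1-methoxy-2,3-dimethylbenzene
Product: 4 5-bromo-2,3-dimethylphenol
Conditions: 48% aq. HBr, AcOH, 110 °C
Reagents that add atoms: none
Why: Acid-mediated aryl methyl ether cleavage (protonation, then SN2 attack of bromide on the methyl group) should unmask the phenol without touching the aryl bromide.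

Step 3
Reactants: 4 5-bromo-2,3-dimethylphenol; 5 3-chloro-2-methylprop-1-ene (methallyl chloride)
Product: 6 5-bromo-1,2-dimethyl-3-[(2-methylprop-2-en-1-yl)oxy]benzene
Conditions: K2CO3, DMF, 60 °C
Reagents that add atoms: none
Why: Williamson ether synthesis of the phenoxide with a reactive allylic chloride; the methallyl ether masks the phenol for the Grignard step and is the substrate of the later Claisen rearrangement.

Step 4
Reactants: 7 2-bromo-5-methoxy-1,3-dimethylbenzene (4-bromo-3,5-dimethylanisole)
Product: 8 2-bromo-1-(bromomethyl)-5-methoxy-3-methylbenzene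
Conditions: NBS (1.0 equiv), AIBN (cat.), PhCF3, 80 °C
Reagents that add atoms: N-bromosuccinimide, BrN1C(=O)CCC1=O
Why: Wohl–Ziegler benzylic bromination; the two methyl groups of 7 are equivalent, so one equivalent of NBS under radical conditions in a non-polar medium should give the mono-bromide in preference to ring bromination.

Step 5
Reactants: 9 (R)-2-methylglycidol, [(2R)-2-methyloxiran-2-yl]methanol
Product: 10 [(2S)-2-methyloxiran-2-yl]methyl 4-methylbenzenesulfonate
Conditions: TsCl, Et3N, DMAP (cat.), CH2Cl2, 0 °C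
Reagents that add atoms: 4-methylbenzenesulfonyl chloride, Cc1ccc(cc1)S(Cl)(=O)=O
Why: Sulfonylation of the primary alcohol; no bond to the stereocentre is touched (the descriptor changes from R to S only because the CH2OTs group gains priority).

Step 6
Reactants: 8 2-bromo-1-(bromomethyl)-5-methoxy-3-methylbenzene; 10 [(2S)-2-methyloxiran-2-yl]methyl 4-methylbenzenesulfonate
Product: 13 (2S)-2-[2-(2-bromo-5-methoxy-3-methylphenyl)ethyl]-2-methyloxirane, via benzylic Grignard reagent 11 (not isolated), via hydroxy tosylate 12 (not isolated)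
Conditions: Mg, Et2O, 0 °C; then 10, CuI (10 mol %), THF, −40 to 0 °C; then MeOH, K2CO3, rt
Reagents that add atoms: magnesium, [Mg] (retained only in 11)
Why: Copper-catalysed Grignard opening of the epoxide at its unsubstituted CH2, then base-induced 3-exo-tet displacement of the tosylate by the tertiary alkoxide (epoxide relay); the quaternary stereocentre keeps all four of its bonds, so its configuration is carried over.

Step 7
Reactants: 6 5-bromo-1,2-dimethyl-3-[(2-methylprop-2-en-1-yl)oxy]benzene; 13 (2S)-2-[2-(2-bromo-5-methoxy-3-methylphenyl)ethyl]-2-methyloxirane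
Product: 15 (2S)-4-(2-bromo-5-methoxy-3-methylphenyl)-1-{3,4-dimethyl-5-[(2-methylprop-2-en-1-yl)oxy]phenyl}-2-methylbutan-2-ol, via aryl Grignard reagent 14 (not isolated)
Conditions: Mg, THF, 50 °C; then 13, CuI (10 mol %), THF, −30 °C to rt; aqueous work-up
Reagents that add atoms: magnesium, [Mg] (retained only in 14)
Why: Copper-catalysed aryl Grignard opening of the 2,2-disubstituted epoxide at its CH2 terminus (SN2) creates the aryl–CH2 bond and leaves the tertiary carbinol stereocentre untouched; the aryl bromide of 13 is inert to the Grignard reagent.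

Step 8
Reactants: 15 (2S)-4-(2-bromo-5-methoxy-3-methylphenyl)-1-{3,4-dimethyl-5-[(2-methylprop-2-en-1-yl)oxy]phenyl}-2-methylbutan-2-ol
Product: 16 3-[(2S)-4-(2-bromo-5-methoxy-3-methylphenyl)-2-hydroxy-2-methylbutyl]-5,6-dimethyl-2-(2-methylprop-2-en-1-yl)phenol
Conditions: PhNEt2, 190 °C (sealed tube)
Reagents that add atoms: none
Why: Aromatic Claisen rearrangement ([3,3]-sigmatropic shift, then tautomerisation) should deliver the methallyl group to the only free ortho position of the ether, the carbon between the oxygen-bearing and the side-chain-bearing carbons.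

Step 9
Reactants: 16 3-[(2S)-4-(2-bromo-5-methoxy-3-methylphenyl)-2-hydroxy-2-methylbutyl]-5,6-dimethyl-2-(2-methylprop-2-en-1-yl)phenol
Product: 17 3-{[(2S)-6-methoxy-2,8-dimethyl-3,4-dihydro-2H-chromen-2-yl]methyl}-5,6-dimethyl-2-(2-methylprop-2-en-1-yl)phenol
Conditions: Pd(OAc)2 (5 mol %), 2-(di-tert-butylphosphino)-1,1'-binaphthyl (6 mol %), Cs2CO3, toluene, 80 °C
Reagents that add atoms: none
Why: Intramolecular Buchwald–Hartwig etherification (oxidative addition, alkoxide binding, C–O reductive elimination) closes the dihydropyran ring through the tertiary alkoxide, which has no hydrogen on the carbinol carbon; the carbinol C–O bond is not broken, so chroman C2 retains its configuration, and the doubly ortho-substituted phenoxide should not compete as a nucleophile.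

Step 10
Reactants: 17 3-{[(2S)-6-methoxy-2,8-dimethyl-3,4-dihydro-2H-chromen-2-yl]methyl}-5,6-dimethyl-2-(2-methylprop-2-en-1-yl)phenol; 18 1,3-dibromoprop-1-ene (E/Z mixture)
Product: 20 (6S)-6-(3-bromoprop-2-en-1-yl)-3-{[(2S)-6-methoxy-2,8-dimethyl-3,4-dihydro-2H-chromen-2-yl]methyl}-5,6-dimethyl-2-(2-methylprop-2-en-1-yl)cyclohexa-2,4-dien-1-one (E/Z mixture at the bromoalkene), via bromomagnesium phenoxide 19 (not isolated)
Conditions: EtMgBr (1.0 equiv), toluene, 0 °C; 2,2'-(propane-2,2-diyl)bis(4-tert-butyl-4,5-dihydro-1,3-oxazole) (t-Bu-box, 1.1 equiv, the enantiomer that delivers 6S); then 18 (1.5 equiv), −20 °C to rt; cold aqueous work-up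
Reagents that add atoms: ethylmagnesium bromide, CC[Mg]Br (magnesium and bromine retained only in 19)
Why: Proposed new method: in toluene the bromomagnesium phenoxide is a tight O–Mg species, so C–C bond formation should occur at an ortho carbon through a closed transition state in which magnesium bridges the phenoxide oxygen and the departing bromide of the allylic CH2Br group (SN2, irreversible, so the non-aromatic dienone is a kinetic product that cannot revert), at the methyl-bearing ortho carbon (future C3a) in preference to the methallyl-bearing one that is flanked by the chromanylmethyl group, while the C2-symmetric bis(oxazoline) on magnesium covers one face of the phenoxide next to the reacting carbon and should direct the electrophile to the other face to set 6S; the closest known reaction type is the ortho-selective C-allylation of 2,6-dialkylphenoxide metal salts in non-polar solvents to racemic 6-allylcyclohexa-2,4-dienones, combined with bis(oxazoline)–metal control of enolate alkylation.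

Step 11
Reactants: 20 (6S)-6-(3-bromoprop-2-en-1-yl)-3-{[(2S)-6-methoxy-2,8-dimethyl-3,4-dihydro-2H-chromen-2-yl]methyl}-5,6-dimethyl-2-(2-methylprop-2-en-1-yl)cyclohexa-2,4-dien-1-one
Product: 21 (3aS,7aR)-6-{[(2S)-6-methoxy-2,8-dimethyl-3,4-dihydro-2H-chromen-2-yl]methyl}-3a,7a-dimethyl-5-(2-methylprop-2-en-1-yl)-3,3a,7,7a-tetrahydro-4H-inden-4-one
Conditions: n-Bu3SnH (1.3 equiv, syringe pump), 2,2'-azobis(4-methoxy-2,4-dimethylvaleronitrile) (0.3 equiv), benzene (0.01 M), 35 °C; then DBU (0.2 equiv), rt
Reagents that add atoms: none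
Why: Bromine abstraction by Bu3Sn• gives a rapidly inverting σ-vinyl radical at C1, which adds 5-exo-trig to C7a, the δ-terminus of the C4=O/C5=C6/C7=C7a dienone, and the resulting oxygen-stabilised pentadienyl-type radical takes hydrogen from the stannane at C7 (any C6=C7 isomer is brought into conjugation by DBU), so the ring, the second quaternary centre and the tetrasubstituted enone arise together. The closest known reaction type is the 5-exo cyclisation of vinyl radicals onto enones (intramolecular Giese addition), here in its vinylogous 1,6 form. The cyclopentene ring closes in the 5-exo-trig mode; 6-endo attack at C7 would give an unstabilised tertiary radical and opposes the polarity of the nucleophilic radical. The new stereocentre C7a is controlled by C3a: the three-atom tether reaches C7a only on the face that carries it, so only the cis ring fusion with both methyls on the same face can form (3aS,7aR in 21, which becomes 3aS,7aS once C1=C2 is saturated). The step needs cyclisation to outrun direct reduction and the thermal [3,3] shift of the bromoallyl group to C7, which slow stannane addition at high dilution and initiation at 35 °C should secure; the methallyl alkene is out of reach of the radical.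

Step 12
Reactants: 21 (3aS,7aR)-6-{[(2S)-6-methoxy-2,8-dimethyl-3,4-dihydro-2H-chromen-2-yl]methyl}-3a,7a-dimethyl-5-(2-methylprop-2-en-1-yl)-3,3a,7,7a-tetrahydro-4H-inden-4-one
Product: 23 (3aS,7aR)-5-(2-hydroxy-2-methylpropyl)-6-{[(2S)-6-methoxy-2,8-dimethyl-3,4-dihydro-2H-chromen-2-yl]methyl}-3a,7a-dimethyl-3,3a,7,7a-tetrahydro-4H-inden-4-one, via tertiary hydroperoxide 22 (not isolated)
Conditions: Mn(dpm)3 (10 mol %), PhSiH3, O2 (1 atm), i-PrOH/CH2Cl2, 0 °C; then PPh3
Reagents that add atoms: dioxygen, O=O
Why: Mukaiyama hydration (metal-hydride hydrogen-atom transfer to the 1,1-disubstituted alkene, trapping of the tertiary radical by O2, reduction of the hydroperoxide) should be Markovnikov and selective for the methallyl group over the 1,2-disubstituted cyclopentene and the electron-poor tetrasubstituted enone.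

Step 13
Reactants: 23 (3aS,7aR)-5-(2-hydroxy-2-methylpropyl)-6-{[(2S)-6-methoxy-2,8-dimethyl-3,4-dihydro-2H-chromen-2-yl]methyl}-3a,7a-dimethyl-3,3a,7,7a-tetrahydro-4H-inden-4-one
Product: 24 (3aS,7aS)-5-(2-hydroxy-2-methylpropyl)-6-{[(2S)-6-methoxy-2,8-dimethyl-3,4-dihydro-2H-chromen-2-yl]methyl}-3a,7a-dimethyl-1,2,3,3a,7,7a-hexahydro-4H-inden-4-one (target)
Conditions: H2 (3 atm), RhCl(PPh3)3 (10 mol %), benzene/EtOH, rt
Reagents that add atoms: none
Why: Homogeneous hydrogenation with RhCl(PPh3)3 should reduce only the cis-disubstituted cyclopentene, the tetrasubstituted enone and the arene being inert to this catalyst; no stereocentre is formed or touched.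

**Compound list**

1 | 2,3-dimethylanisole (1-methoxy-2,3-dimethylbenzene) | COc1cccc(C)c1C | starting material
2 | 2-(3-methoxy-4,5-dimethylphenyl)-4,4,5,5-tetramethyl-1,3,2-dioxaborolane | COc1cc(B2OC(C)(C)C(C)(C)O2)cc(C)c1C | intermediate (not isolated)
3 | 5-bromo-1-methoxy-2,3-dimethylbenzene | COc1cc(Br)cc(C)c1C | intermediate
4 | 5-bromo-2,3-dimethylphenol | Oc1cc(Br)cc(C)c1C | intermediate
5 | 3-chloro-2-methylprop-1-ene (methallyl chloride) | CC(=C)CCl | starting material
6 | 5-bromo-1,2-dimethyl-3-[(2-methylprop-2-en-1-yl)oxy]benzene | CC(=C)COc1cc(Br)cc(C)c1C | intermediate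
7 | 2-bromo-5-methoxy-1,3-dimethylbenzene (4-bromo-3,5-dimethylanisole) | COc1cc(C)c(Br)c(C)c1 | starting material
8 | 2-bromo-1-(bromomethyl)-5-methoxy-3-methylbenzene | COc1cc(C)c(Br)c(CBr)c1 | intermediate
9 | (R)-2-methylglycidol, [(2R)-2-methyloxiran-2-yl]methanol | C[C@@]1(CO)CO1 | starting material
10 | [(2S)-2-methyloxiran-2-yl]methyl 4-methylbenzenesulfonate | C[C@@]1(COS(=O)(=O)c2ccc(C)cc2)CO1 | intermediate
11 | (2-bromo-5-methoxy-3-methylbenzyl)magnesium bromide | COc1cc(C)c(Br)c(C[Mg]Br)c1 | intermediate (not isolated)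
12 | (2S)-4-(2-bromo-5-methoxy-3-methylphenyl)-2-hydroxy-2-methylbutyl 4-methylbenzenesulfonate | C[C@@](O)(COS(=O)(=O)c1ccc(C)cc1)CCc1cc(OC)cc(C)c1Br | intermediate (not isolated)
13 | (2S)-2-[2-(2-bromo-5-methoxy-3-methylphenyl)ethyl]-2-methyloxirane | C[C@@]1(CO1)CCc1cc(OC)cc(C)c1Br | intermediate
14 | {3,4-dimethyl-5-[(2-methylprop-2-en-1-yl)oxy]phenyl}magnesium bromide | Cc1cc([Mg]Br)cc(OCC(C)=C)c1C | intermediate (not isolated)
15 | (2S)-4-(2-bromo-5-methoxy-3-methylphenyl)-1-{3,4-dimethyl-5-[(2-methylprop-2-en-1-yl)oxy]phenyl}-2-methylbutan-2-ol | C[C@@](O)(Cc1cc(C)c(C)c(OCC(C)=C)c1)CCc1cc(OC)cc(C)c1Br | intermediate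
16 | 3-[(2S)-4-(2-bromo-5-methoxy-3-methylphenyl)-2-hydroxy-2-methylbutyl]-5,6-dimethyl-2-(2-methylprop-2-en-1-yl)phenol | C[C@@](O)(Cc1cc(C)c(C)c(O)c1CC(C)=C)CCc1cc(OC)cc(C)c1Br | intermediate
17 | 3-{[(2S)-6-methoxy-2,8-dimethyl-3,4-dihydro-2H-chromen-2-yl]methyl}-5,6-dimethyl-2-(2-methylprop-2-en-1-yl)phenol | COc1cc(C)c2c(c1)CC[C@@](C)(Cc1cc(C)c(C)c(O)c1CC(C)=C)O2 | intermediate
18 | 1,3-dibromoprop-1-ene (E/Z mixture) | BrCC=CBr | starting material
19 | bromomagnesium phenoxide of 17 | COc1cc(C)c2c(c1)CC[C@@](C)(Cc1cc(C)c(C)c(O[Mg]Br)c1CC(C)=C)O2 | intermediate (not isolated)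
20 | (6S)-6-(3-bromoprop-2-en-1-yl)-3-{[(2S)-6-methoxy-2,8-dimethyl-3,4-dihydro-2H-chromen-2-yl]methyl}-5,6-dimethyl-2-(2-methylprop-2-en-1-yl)cyclohexa-2,4-dien-1-one (E/Z mixture at the bromoalkene) | COc1cc(C)c2c(c1)CC[C@@](C)(CC1=C(CC(C)=C)C(=O)[C@@](C)(CC=CBr)C(C)=C1)O2 | intermediate
21 | (3aS,7aR)-6-{[(2S)-6-methoxy-2,8-dimethyl-3,4-dihydro-2H-chromen-2-yl]methyl}-3a,7a-dimethyl-5-(2-methylprop-2-en-1-yl)-3,3a,7,7a-tetrahydro-4H-inden-4-one | COc1cc(C)c2c(c1)CC[C@@](C)(CC1=C(CC(C)=C)C(=O)[C@@]3(C)CC=C[C@@]3(C)C1)O2 | intermediate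
22 | (3aS,7aR)-5-(2-hydroperoxy-2-methylpropyl)-6-{[(2S)-6-methoxy-2,8-dimethyl-3,4-dihydro-2H-chromen-2-yl]methyl}-3a,7a-dimethyl-3,3a,7,7a-tetrahydro-4H-inden-4-one | COc1cc(C)c2c(c1)CC[C@@](C)(CC1=C(CC(C)(C)OO)C(=O)[C@@]3(C)CC=C[C@@]3(C)C1)O2 | intermediate (not isolated)
23 | (3aS,7aR)-5-(2-hydroxy-2-methylpropyl)-6-{[(2S)-6-methoxy-2,8-dimethyl-3,4-dihydro-2H-chromen-2-yl]methyl}-3a,7a-dimethyl-3,3a,7,7a-tetrahydro-4H-inden-4-one | COc1cc(C)c2c(c1)CC[C@@](C)(CC1=C(CC(C)(C)O)C(=O)[C@@]3(C)CC=C[C@@]3(C)C1)O2 | intermediate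
24 | (3aS,7aS)-5-(2-hydroxy-2-methylpropyl)-6-{[(2S)-6-methoxy-2,8-dimethyl-3,4-dihydro-2H-chromen-2-yl]methyl}-3a,7a-dimethyl-1,2,3,3a,7,7a-hexahydro-4H-inden-4-one | COc1cc(C)c2c(c1)CC[C@@](C)(CC1=C(CC(C)(C)O)C(=O)[C@@]3(C)CCC[C@@]3(C)C1)O2 | target

**Totals and risks**

Total step count: 13. Longest linear sequence: 10 steps (steps 1, 2, 3, 7, 8, 9, 10, 11, 12, 13).

Steps most likely to fail:

Step 10 (proposed new method). What may go wrong: poor facial discrimination in the C-alkylation, competing O-alkylation, and rearomatisation of the dienone by a dienone–phenol shift promoted by magnesium salts. Fallback with known chemistry: from 17, deprotonation with NaH in toluene gives the sodium phenoxide F1. Its heterogeneous alkylation with 18 at 25–40 °C (the classical ortho-C-alkylation of sodium 2,6-dialkylphenoxides in a non-polar solvent) gives 20 together with its 6R epimer F2, without facial bias. The mixture is taken through the conditions of step 11, and the cyclised pair, 21 and its (3aR,7aS) diastereomer F3, is separated by preparative HPLC on a chiral stationary phase. The route is rejoined at 21, at the cost of half the material.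

Step 11. What may go wrong: hydrogen transfer to the vinyl radical before ring closure, and thermal [3,3] migration of the bromoallyl group to C7 with rearomatisation. Fallback: from 20, a reductive Heck cyclisation (Pd(OAc)2, PPh3, HCO2Na, Et4NCl, DMF, 50 °C) replaces the radical chain by organopalladium chemistry. Zerovalent palladium inserts into the vinyl bromide, 5-exo syn-carbopalladation across C7a=C7 forms the same C1–C7a bond on the tether face, the C7–palladium species has no syn β-hydrogen and is reduced by formate. This gives 21 directly.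

Step 9. What may go wrong: sequestration of the catalyst by the free hindered phenoxide and slow oxidative addition at the doubly ortho-substituted aryl bromide. Fallback: from 15, before the Claisen rearrangement and with the phenol still masked, a copper-mediated Ullmann-type etherification (CuI, 3,4,7,8-tetramethyl-1,10-phenanthroline, Cs2CO3, toluene, 110 °C; allyl ethers are inert to copper) closes the pyran ring to the chroman methallyl ether F4. Claisen rearrangement of F4 (PhNEt2, 190 °C) then gives 17, where the route is rejoined.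

**Further compounds**

F1 | step 10 | sodium phenoxide of 17 | COc1cc(C)c2c(c1)CC[C@@](C)(Cc1cc(C)c(C)c([O-])c1CC(C)=C)O2.[Na+]
F2 | step 10 | (6R)-6-(3-bromoprop-2-en-1-yl)-3-{[(2S)-6-methoxy-2,8-dimethyl-3,4-dihydro-2H-chromen-2-yl]methyl}-5,6-dimethyl-2-(2-methylprop-2-en-1-yl)cyclohexa-2,4-dien-1-one | COc1cc(C)c2c(c1)CC[C@@](C)(CC1=C(CC(C)=C)C(=O)[C@](C)(CC=CBr)C(C)=C1)O2
F3 | step 10 | (3aR,7aS)-6-{[(2S)-6-methoxy-2,8-dimethyl-3,4-dihydro-2H-chromen-2-yl]methyl}-3a,7a-dimethyl-5-(2-methylprop-2-en-1-yl)-3,3a,7,7a-tetrahydro-4H-inden-4-one | COc1cc(C)c2c(c1)CC[C@@](C)(CC1=C(CC(C)=C)C(=O)[C@]3(C)CC=C[C@]3(C)C1)O2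
F0 | step 11 | none | none
F4 | step 9 | (2S)-2-{3,4-dimethyl-5-[(2-methylprop-2-en-1-yl)oxy]benzyl}-6-methoxy-2,8-dimethyl-3,4-dihydro-2H-chromene | COc1cc(C)c2c(c1)CC[C@@](C)(Cc1cc(C)c(C)c(OCC(C)=C)c1)O2
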